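**Plan**

- Retrosynthesis: the C11=C13 alkene is cut first (β-elimination of a C13 oxygen). The C4–C5 bond is cut next, which opens the oxirane and the ten-membered ring together to a C5 aldehyde and a C4 sulfonium ylide. Further cuts: the C8 ester, C10=C1 (cross-metathesis), C9–C10 (aldol), C5/C9 (ozonolysis of a C5=C9 cyclopentene), C6–O (iodolactonisation), C7–C11 (Claisen).
- Forward order: cyclopentene → cis-fused γ-lactone → ring cleavage with a temporary C5–O8 lactol ring → chain growth at C9 and C1 → lactol opened and O8 angeloylated → ten-membered ring and oxirane closed in one event → methylene lactone unmasked.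
- Enabling feature: the C4–C5 bond belongs to both the oxirane and the ten-membered carbocycle. C5 (a CH next to the lactone carbinol C6) can be an aldehyde carbon, and C4 (bearing C15 and C3) can be the carbon of a secondary sulfonium ylide, so one carbonyl-plus-ylide epoxidation closes both rings.
- Stereochemistry: C6, C7 and C8 come from (1R,4S)-cis-4-acetoxycyclopent-2-en-1-ol by suprafacial Claisen transfer and cis-iodolactonisation. C9 comes from a chelation-controlled aldol. C5 and C4 are set in the key step (by C6 and by the cis ring fusion). The C10=C1 geometry comes from thermodynamic cross-metathesis, and the angelate from angelic acid without isomerisation.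
- Helpers, all removed after use: the lactol (masks C5, keeps O8 apart from O9), the C11 silyloxymethyl group (masked C13 methylene), the diphenylsulfonium group.

Key step: step 19

Remark: C1–C15 is the germacrane numbering of the target (C12 lactone carbonyl, C13 methylene carbon, C14 ester carbon, C15 methyl); O6, O8, O9 are the oxygens on those carbons; TBS = tert-butyldimethylsilyl, TES = triethylsilyl. The centres at C11 (6–36), C4 (21–31), C10 (17, 18) and the anomeric C5 of the lactols are mixtures that are removed or set later, so they carry no descriptor. Compounds 4, 15, 20, 27 and 2-methylhexa-1,5-diene are taken as purchased.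

**Route**

Step 1
Reactants: 1 (1R,4S)-cis-4-acetoxycyclopent-2-en-1-ol
Product: 2 (1S,4R)-4-(triethylsilyloxy)cyclopent-2-en-1-yl acetate
Conditions: TESCl, imidazole, CH2Cl2, 0 °C
Reagents that add atoms: chlorotriethylsilane, CC[Si](Cl)(CC)CC
Why: Silylation of the only free hydroxyl (the later O8); no stereocentre is formed or touched.

Step 2
Reactants: 2 (1S,4R)-4-(triethylsilyloxy)cyclopent-2-en-1-yl acetate
Product: 3 (1S,4R)-4-(triethylsilyloxy)cyclopent-2-en-1-ol
Conditions: K2CO3 (cat.), MeOH, 0 °C
Reagents that add atoms: none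
Why: Base-catalysed transesterification removes the acetate while the secondary triethylsilyl ether should survive the cold carbonate conditions; no stereocentre is touched.

Step 3
Reactants: 3 (1S,4R)-4-(triethylsilyloxy)cyclopent-2-en-1-ol; 4 3-(tert-butyldimethylsilyloxy)propanoic acid
Product: 5 (1S,4R)-4-(triethylsilyloxy)cyclopent-2-en-1-yl 3-(tert-butyldimethylsilyloxy)propanoate
Conditions: DCC, DMAP (cat.), CH2Cl2, 0 °C → rt
Reagents that add atoms: none
Why: Steglich esterification joins alcohol and acid under neutral conditions that leave both silyl ethers and the allylic stereocentres intact.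

Step 4
Reactants: 5 (1S,4R)-4-(triethylsilyloxy)cyclopent-2-en-1-yl 3-(tert-butyldimethylsilyloxy)propanoate
Product: 8 3-(TBS-oxy)-2-[cis-5-(triethylsilyloxy)cyclopent-2-en-1-yl]propanoic acid, via silyl ketene acetal 6 (not isolated), via trimethylsilyl ester 7 (not isolated)
Conditions: LiN(iPr)2, Me3SiCl, THF, −78 °C → rt; aqueous work-up
Reagents that add atoms: chlorotrimethylsilane, C[Si](C)(C)Cl (its atoms stay only in intermediates 6 and 7)
Why: Ireland–Claisen rearrangement: the silyl ketene acetal, trapped at −78 °C before the β-silyloxy group can eliminate, undergoes a suprafacial [3,3] shift on the ring face that carried the ester oxygen, so C11 is delivered to C7 cis to the C8 silyl ether (the C11 centre forms as a mixture and is removed in step 21).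

Step 5
Reactants: 8 3-(TBS-oxy)-2-[cis-5-(triethylsilyloxy)cyclopent-2-en-1-yl]propanoic acid
Product: 9 cis-fused iodolactone (6-iodo-4-TES-oxy-3-(TBS-oxymethyl)hexahydro-2H-cyclopenta[b]furan-2-one; iodine trans to the lactone oxygen)
Conditions: I2, NaHCO3, MeCN/H2O, 0 °C
Reagents that add atoms: iodine, II
Why: Iodolactonisation: the carboxylate tethered at C7 opens the iodonium ion at C6 in a 5-exo mode from its own face, giving the cis-fused γ-lactone (O6 cis to C11 and O8) with iodine at C5 trans to O6.

Step 6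
Reactants: 9 cis-fused iodolactone
Product: 10 4-(triethylsilyloxy)-3-(TBS-oxymethyl)-3,3a,4,6a-tetrahydro-2H-cyclopenta[b]furan-2-one (all-cis at C3a; C4; C6a)
Conditions: DBU, toluene, 80 °C
Reagents that add atoms: none
Why: E2 dehydroiodination: only a C9 hydrogen is anti-periplanar to the C5 iodine (H6 is cis to it), so the C5=C9 alkene forms.

Step 7
Reactants: 10 silyl-protected bicyclic alkene lactone
Product: 11 4-hydroxy-3-(TBS-oxymethyl)-3,3a,4,6a-tetrahydro-2H-cyclopenta[b]furan-2-one (all-cis)
Conditions: AcOH/THF/H2O (3:1:1), rt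
Reagents that add atoms: none
Why: Acid-catalysed desilylation cleaves the secondary triethylsilyl ether far faster than the primary TBS ether, and the non-basic medium avoids migration of the lactone to the freed O8.

Step 8
Reactants: 11 hydroxy alkene lactone
Product: 14 O-triethylsilyl lactol aldehyde (γ-lactone cis-fused at C6–C7 to the C5–O8 tetrahydrofuran; C9 formyl group on C8 trans to the lactone ring), via ozonide 12 (not isolated), via lactol aldehyde 13 (not isolated)
Conditions: O3, CH2Cl2, −78 °C; PPh3; then TESCl, imidazole, 0 °C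
Reagents that add atoms: ozone, [O-][O+]=O; chlorotriethylsilane, CC[Si](Cl)(CC)CC
Why: Ozonolysis with reductive work-up cleaves C5=C9; the cis O8–H closes onto the C5 aldehyde as the only possible five-membered lactol (it cannot reach C9), which tells C5 from C9, and silylation of the lactol hydroxyl locks this furanose form.

Step 9
Reactants: 14 O-triethylsilyl lactol aldehyde; 15 methyl 3-(dimethylamino)propanoate
Product: 17 β-hydroxy α-(dimethylaminomethyl) ester (C9 carbinol; C10 epimers), via lithium enolate 16 (not isolated)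
Conditions: 15, LiN(iPr)2, THF, −78 °C; then 14 precomplexed with MgBr2·OEt2, −78 °C; NH4Cl
Reagents that add atoms: lithium diisopropylamide, [Li+].CC(C)[N-]C(C)C (lithium stays only in intermediate 16)
Why: Aldol addition of an ester enolate (an acrylate α-anion equivalent) to the magnesium chelate of the α-alkoxy aldehyde (C9=O and ring oxygen O8): attack from the face away from C7 sets C9 with the 8,9-threo relation, and the C10 centre is removed in step 10.

Step 10
Reactants: 17 β-hydroxy α-(dimethylaminomethyl) ester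
Product: 19 2-substituted acrylate alcohol (Morita–Baylis–Hillman-type; C10=CH2; free C9–OH), via ammonium iodide 18 (not isolated)
Conditions: MeI, THF, rt; then DBU, 0 °C
Reagents that add atoms: iodomethane, CI (its atoms stay only in intermediate 18)
Why: Quaternisation of the amine and E1cB (Hofmann-type) elimination of trimethylamine from the β-ammonio ester give the acrylate; C9 is not touched.

Step 11
Reactants: 20 hex-5-en-2-ol (racemic)
Product: 21 5-bromohex-1-ene (racemic)
Conditions: CBr4, PPh3, CH2Cl2, 0 °C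
Reagents that add atoms: carbon tetrabromide, BrC(Br)(Br)Br
Why: Appel reaction of a secondary alcohol; the centre (later C4) is racemic and becomes a planar ylide carbon in step 19.

Step 12
Reactants: 19 2-substituted acrylate alcohol; 21 5-bromohex-1-ene
Product: 22 bromo enoate alcohol (C10=C1 with C2 trans to the ester and cis to C9; C4 bromide)
Conditions: second-generation Hoveyda–Grubbs catalyst (10 mol%), 21 (5 equiv), CH2Cl2, 40 °C
Reagents that add atoms: none
Why: Olefin cross-metathesis between the 1,1-disubstituted acrylate and a terminal alkene should give the trisubstituted enoate under thermodynamic control with C2 trans to the ester (E), the geometry the ring needs.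

Step 13
Reactants: 22 bromo enoate alcohol
Product: 23 C9 TBS ether of 22
Conditions: TBSOTf, 2,6-lutidine, CH2Cl2, −78 → 0 °C
Reagents that add atoms: tert-butyldimethylsilyl trifluoromethanesulfonate, CC(C)(C)[Si](C)(C)OS(=O)(=O)C(F)(F)F
Why: Silylation of the hindered allylic C9 alcohol with a silyl triflate; this group keeps O9 apart from O8 when the lactol is opened.

Step 14
Reactants: 23 C9 TBS ether
Product: 25 C5,C8-diol (open chain; γ-lactone on O6; primary C5–OH; secondary C8–OH), via lactol 24 (not isolated)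
Conditions: Bu4NF, AcOH, THF, 0 °C; then NaBH4, MeOH, −20 °C
Reagents that add atoms: none
Why: Buffered fluoride cleaves the acetal-like anomeric silyl ether much faster than the two TBS ethers, and borohydride reduces the open hydroxy-aldehyde form of the lactol, freeing O8 and C5–OH without touching a stereocentre.

Step 15
Reactants: 25 C5,C8-diol
Product: 26 C5 triethylsilyl ether with free C8–OH
Conditions: TESCl (1.05 equiv), imidazole, CH2Cl2, −78 → −40 °C
Reagents that add atoms: chlorotriethylsilane, CC[Si](Cl)(CC)CC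
Why: Selective silylation of the primary C5 alcohol over the hindered secondary C8 alcohol at low temperature.

Step 16
Reactants: 26 C5 triethylsilyl ether; 27 angelic acid
Product: 29 C8 angelate, via mixed anhydride 28 (not isolated)
Conditions: 27, 2,4,6-Cl3C6H2COCl, Et3N, toluene, rt; then 26, toluene, 70 °C
Reagents that add atoms: 2,4,6-trichlorobenzoyl chloride, O=C(Cl)c1c(Cl)cc(Cl)cc1Cl (its atoms stay only in intermediate 28)
Why: Yamaguchi esterification through the preformed mixed anhydride, a protocol that acylates hindered alcohols with angelic acid without isomerisation to the tiglate; the (Z) geometry comes from angelic acid.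

Step 17
Reactants: 29 C8 angelate
Product: 30 C5 aldehyde (α-acyloxy aldehyde on the lactone carbinol C6)
Conditions: (COCl)2, DMSO, CH2Cl2, −78 → −40 °C; iPr2NEt, −78 → 0 °C
Reagents that add atoms: none
Why: Swern oxidation converts a primary triethylsilyl ether directly into the aldehyde while TBS ethers remain, and the hindered amine at low temperature limits epimerisation at C6.

Step 18
Reactants: 30 C5 aldehyde
Product: 31 C4 diphenylsulfonium tetrafluoroborate
Conditions: Ph2S (10 equiv), AgBF4, 2,6-di-tert-butyl-4-methylpyridine, CH2Cl2, 0 °C → rt, dark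
Reagents that add atoms: diphenyl sulfide, c1ccc(Sc2ccccc2)cc1; silver tetrafluoroborate, [Ag+].F[B-](F)(F)F
Why: Silver-assisted S-alkylation of diphenyl sulfide by the secondary bromide, the usual way to isopropyl-type diphenylsulfonium salts; the C4 centre needs no control.

Step 19
Reactants: 31 C4 diphenylsulfonium tetrafluoroborate
Product: 34 macrocyclic 4,5-epoxide (ten-membered ring; C9 and C13 TBS ethers), via sulfonium ylide 32 (not isolated), via betaine 33 (not isolated)
Conditions: KN(SiMe3)2 (1.05 equiv), THF, 2 mM, slow addition, −78 → −30 °C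
Reagents that add atoms: none
Why: Proposed new method: deprotonation of the secondary diphenylsulfonium salt at C4 gives a non-stabilised ylide whose carbanion adds to the C5 aldehyde (closing the ten-membered carbocycle in a 10-exo-trig mode), and the betaine collapses by anti-periplanar 3-exo-tet displacement of diphenyl sulfide by the C5 alkoxide, which closes the oxirane. The closest known reaction type is the Corey–Chaykovsky epoxidation of aldehydes with diphenylsulfonium isopropylide-type ylides, together with intramolecular sulfonium-ylide epoxidations that close five- to seven-membered rings; a ten-membered carbocycle has not been closed in this way. C5 is set by the C6 stereocentre of the lactone: with the C5=O dipole opposed to the C6–O bond the tether can deliver C4 only from the C7 side, which gives the 5,6-threo relation (5S). C4 is set by the ring: only the betaine leading to the cis-fused oxirane (C3 and C6 on the same side) can reach the anti-periplanar O–/S+ geometry without the strain of a trans-fused ten-membered ring, and closure with inversion at C4 gives 4R. The step needs ylide formation in preference to enolisation at C6 and ring closure in preference to oligomerisation; the sulfonium C–H is the most acidic site, one equivalent of a hindered amide base is used at −78 °C, and high dilution is applied. The C10=C1 enoate cannot be attacked intramolecularly because C1 is only three bonds from C4 and the ester carbonyl is trans to the chain, the angelate is too hindered, and the methylene lactone is still masked as the C13 silyl ether.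

Step 20
Reactants: 34 macrocyclic 4,5-epoxide
Product: 35 C9,C13-diol
Conditions: HF·pyridine, pyridine, THF, 0 °C → rt
Reagents that add atoms: none
Why: Fluoride-mediated desilylation under pyridine-buffered, non-basic conditions, which should spare the oxirane and prevent migration of the angelate from O8 to the freed O9.

Step 21
Reactants: 35 C9,C13-diol
Product: 37 target CNP0251641.1, via mesylate 36 (not isolated)
Conditions: MsCl (1.1 equiv), Et3N, CH2Cl2, −40 °C; then DBU, 0 °C
Reagents that add atoms: methanesulfonyl chloride, CS(=O)(=O)Cl (its atoms stay only in intermediate 36)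
Why: Selective mesylation of the primary alcohol followed by E1cB elimination from the β-mesyloxy lactone, the classical route to α-methylene-γ-butyrolactones; the C11 centre disappears.

**Compound list**

1 | (1R,4S)-cis-4-acetoxycyclopent-2-en-1-ol | CC(=O)O[C@@H]1C=C[C@H](O)C1 | starting material
2 | (1S,4R)-4-(triethylsilyloxy)cyclopent-2-en-1-yl acetate | CC(=O)O[C@@H]1C=C[C@H](O[Si](CC)(CC)CC)C1 | intermediate
3 | (1S,4R)-4-(triethylsilyloxy)cyclopent-2-en-1-ol | O[C@@H]1C=C[C@H](O[Si](CC)(CC)CC)C1 | intermediate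
4 | 3-(tert-butyldimethylsilyloxy)propanoic acid | CC(C)(C)[Si](C)(C)OCCC(=O)O | starting material
5 | (1S,4R)-4-(triethylsilyloxy)cyclopent-2-en-1-yl 3-(tert-butyldimethylsilyloxy)propanoate | CC(C)(C)[Si](C)(C)OCCC(=O)O[C@@H]1C=C[C@H](O[Si](CC)(CC)CC)C1 | intermediate
6 | O-trimethylsilyl ketene acetal of ester 5 | CC(C)(C)[Si](C)(C)OCC=C(O[Si](C)(C)C)O[C@@H]1C=C[C@H](O[Si](CC)(CC)CC)C1 | intermediate (not isolated)
7 | trimethylsilyl ester of acid 8 | C[Si](C)(C)OC(=O)C(CO[Si](C)(C)C(C)(C)C)[C@H]1C=CC[C@H]1O[Si](CC)(CC)CC | intermediate (not isolated)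
8 | 3-(TBS-oxy)-2-[cis-5-(triethylsilyloxy)cyclopent-2-en-1-yl]propanoic acid (C7–C11 bond cis to O8; C11 epimers) | OC(=O)C(CO[Si](C)(C)C(C)(C)C)[C@H]1C=CC[C@H]1O[Si](CC)(CC)CC | intermediate
9 | cis-fused iodolactone, 6-iodo-4-(triethylsilyloxy)-3-(TBS-oxymethyl)hexahydro-2H-cyclopenta[b]furan-2-one, silyl ether cis to the lactone ring, iodine trans to the lactone oxygen | CC(C)(C)[Si](C)(C)OCC1C(=O)O[C@@H]2[C@H]1[C@H](O[Si](CC)(CC)CC)C[C@H]2I | intermediate
10 | 4-(triethylsilyloxy)-3-(TBS-oxymethyl)-3,3a,4,6a-tetrahydro-2H-cyclopenta[b]furan-2-one, all-cis at C3a, C4, C6a | CC(C)(C)[Si](C)(C)OCC1C(=O)O[C@@H]2[C@H]1[C@H](O[Si](CC)(CC)CC)C=C2 | intermediate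
11 | 4-hydroxy-3-(TBS-oxymethyl)-3,3a,4,6a-tetrahydro-2H-cyclopenta[b]furan-2-one, all-cis | CC(C)(C)[Si](C)(C)OCC1C(=O)O[C@@H]2[C@H]1[C@H](O)C=C2 | intermediate
12 | ozonide (1,2,4-trioxolane across C5 and C9) of 11 | CC(C)(C)[Si](C)(C)OCC1C(=O)O[C@@H]2[C@H]1[C@H](O)C3OOC2O3 | intermediate (not isolated)
13 | lactol aldehyde: γ-lactone cis-fused at C6–C7 to the C5–O8 lactol ring, C9 formyl on C8 trans to the lactone | CC(C)(C)[Si](C)(C)OCC1C(=O)O[C@@H]2[C@H]1[C@@H](C=O)OC2O | intermediate (not isolated)
14 | O-triethylsilyl derivative of lactol aldehyde 13 | CC(C)(C)[Si](C)(C)OCC1C(=O)O[C@@H]2[C@H]1[C@@H](C=O)OC2O[Si](CC)(CC)CC | intermediate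
15 | methyl 3-(dimethylamino)propanoate | CN(C)CCC(=O)OC | starting material
16 | lithium enolate of 15 | [Li+].[O-]C(OC)=CCN(C)C | intermediate (not isolated)
17 | aldol adduct: C9 carbinol (8,9-threo), C10 bearing CO2Me and CH2NMe2 | CC(C)(C)[Si](C)(C)OCC1C(=O)O[C@@H]2[C@H]1[C@@H]([C@@H](O)C(CN(C)C)C(=O)OC)OC2O[Si](CC)(CC)CC | intermediate
18 | trimethylammonium iodide of 17 | CC(C)(C)[Si](C)(C)OCC1C(=O)O[C@@H]2[C@H]1[C@@H]([C@@H](O)C(C[N+](C)(C)C)C(=O)OC)OC2O[Si](CC)(CC)CC.[I-] | intermediate (not isolated)
19 | 2-substituted acrylate alcohol (C10=CH2, free C9–OH) | CC(C)(C)[Si](C)(C)OCC1C(=O)O[C@@H]2[C@H]1[C@@H]([C@@H](O)C(=C)C(=O)OC)OC2O[Si](CC)(CC)CC | intermediate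
20 | hex-5-en-2-ol (racemic) | CC(O)CCC=C | starting material
21 | 5-bromohex-1-ene (racemic) | CC(Br)CCC=C | intermediate
22 | bromo enoate alcohol: (E)-C10=C1 (C2 cis to C9), C4 bromide, free C9–OH | CC(C)(C)[Si](C)(C)OCC1C(=O)O[C@@H]2[C@H]1[C@@H]([C@@H](O)/C(C(=O)OC)=C\CCC(C)Br)OC2O[Si](CC)(CC)CC | intermediate
23 | C9 TBS ether of 22 | CC(C)(C)[Si](C)(C)OCC1C(=O)O[C@@H]2[C@H]1[C@@H]([C@@H](O[Si](C)(C)C(C)(C)C)/C(C(=O)OC)=C\CCC(C)Br)OC2O[Si](CC)(CC)CC | intermediate
24 | free lactol of 23 | CC(C)(C)[Si](C)(C)OCC1C(=O)O[C@@H]2[C@H]1[C@@H]([C@@H](O[Si](C)(C)C(C)(C)C)/C(C(=O)OC)=C\CCC(C)Br)OC2O | intermediate (not isolated)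
25 | open-chain C5,C8-diol with γ-lactone on O6 | CC(C)(C)[Si](C)(C)OCC1C(=O)O[C@@H](CO)[C@H]1[C@H](O)[C@@H](O[Si](C)(C)C(C)(C)C)/C(C(=O)OC)=C\CCC(C)Br | intermediate
26 | C5 triethylsilyl ether of 25 | CC(C)(C)[Si](C)(C)OCC1C(=O)O[C@@H](CO[Si](CC)(CC)CC)[C@H]1[C@H](O)[C@@H](O[Si](C)(C)C(C)(C)C)/C(C(=O)OC)=C\CCC(C)Br | intermediate
27 | angelic acid, (Z)-2-methylbut-2-enoic acid | C/C=C(/C)C(=O)O | starting material
28 | angelic 2,4,6-trichlorobenzoic anhydride | C/C=C(/C)C(=O)OC(=O)c1c(Cl)cc(Cl)cc1Cl | intermediate (not isolated)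
29 | C8 angelate of 26 | CC(C)(C)[Si](C)(C)OCC1C(=O)O[C@@H](CO[Si](CC)(CC)CC)[C@H]1[C@H](OC(=O)/C(C)=C\C)[C@@H](O[Si](C)(C)C(C)(C)C)/C(C(=O)OC)=C\CCC(C)Br | intermediate
30 | C5 aldehyde | CC(C)(C)[Si](C)(C)OCC1C(=O)O[C@@H](C=O)[C@H]1[C@H](OC(=O)/C(C)=C\C)[C@@H](O[Si](C)(C)C(C)(C)C)/C(C(=O)OC)=C\CCC(C)Br | intermediate
31 | C4 diphenylsulfonium tetrafluoroborate of 30 | CC(C)(C)[Si](C)(C)OCC1C(=O)O[C@@H](C=O)[C@H]1[C@H](OC(=O)/C(C)=C\C)[C@@H](O[Si](C)(C)C(C)(C)C)/C(C(=O)OC)=C\CCC(C)[S+](c1ccccc1)c1ccccc1.F[B-](F)(F)F | intermediate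
32 | C4 sulfonium ylide | CC(C)(C)[Si](C)(C)OCC1C(=O)O[C@@H](C=O)[C@H]1[C@H](OC(=O)/C(C)=C\C)[C@@H](O[Si](C)(C)C(C)(C)C)/C(C(=O)OC)=C\CC[C-](C)[S+](c1ccccc1)c1ccccc1 | intermediate (not isolated)
33 | macrocyclic betaine (C5 alkoxide, C4 sulfonium) | CC(C)(C)[Si](C)(C)OCC1C(=O)O[C@@H]2[C@H]1[C@H](OC(=O)/C(C)=C\C)[C@@H](O[Si](C)(C)C(C)(C)C)/C(C(=O)OC)=C\CCC(C)([S+](c1ccccc1)c1ccccc1)C2[O-] | intermediate (not isolated)
34 | macrocyclic (4R,5S)-epoxide, C9 and C13 TBS ethers | CC(C)(C)[Si](C)(C)OCC1C(=O)O[C@@H]2[C@H]1[C@H](OC(=O)/C(C)=C\C)[C@@H](O[Si](C)(C)C(C)(C)C)/C(C(=O)OC)=C\CC[C@@]1(C)O[C@@H]21 | intermediate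
35 | C9,C13-diol | OCC1C(=O)O[C@@H]2[C@H]1[C@H](OC(=O)/C(C)=C\C)[C@@H](O)/C(C(=O)OC)=C\CC[C@@]1(C)O[C@@H]21 | intermediate
36 | C13 mesylate | CS(=O)(=O)OCC1C(=O)O[C@@H]2[C@H]1[C@H](OC(=O)/C(C)=C\C)[C@@H](O)/C(C(=O)OC)=C\CC[C@@]1(C)O[C@@H]21 | intermediate (not isolated)
37 | CNP0251641.1 | C=C1C(=O)O[C@@H]2[C@H]1[C@H](OC(=O)/C(C)=C\C)[C@@H](O)/C(C(=O)OC)=C\CC[C@@]1(C)O[C@@H]21 | target

**Step count and risks**

Total step count: 21. Longest linear sequence: 20 steps (steps 1–10 and 12–21).

Steps most likely to fail: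

1. Step 19 (proposed new method). The base may enolise the aldehyde at C6 instead of forming the ylide (epimerisation), the ylide may react between molecules (oligomerisation), and the facial selectivity at C5 or the cis ring fusion may be poor. Fallback, setting out from 19 and coming back at 34: cross-metathesis of 19 with 2-methylhexa-1,5-diene (second-generation Hoveyda–Grubbs catalyst) should give the isopropenyl enoate alcohol F1. The operations of steps 13–17 would then lead through the C9 silyl ether F2, the diol F3, the primary silyl ether F4 and the angelate F5 to the aldehyde F6. Wittig methylenation (Ph3P=CH2, THF, −78 °C) would give the C5 vinyl compound F7. Ring-closing metathesis (second-generation Grubbs catalyst, toluene, 80 °C, high dilution) would form the C4=C5 bond as the (4Z)-cyclodecadiene F8, the geometry a ten-membered ring imposes. Epoxidation of this only electron-rich alkene with dimethyldioxirane from the outer face would return to 34.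

2. Step 18. Silver-assisted ionisation of the secondary bromide may end in elimination or hydride shift instead of capture by diphenyl sulfide, and adventitious acid may strip silyl ethers. Fallback, setting out from 29 and coming back at 31: SN2 displacement of the bromide with PhSNa (DMF, 0 °C) would give the phenyl sulfide F9. Swern oxidation as in step 17 would give the sulfide aldehyde F10. Copper-catalysed S-phenylation with diphenyliodonium tetrafluoroborate (cat. Cu(OAc)2, 1,2-dichloroethane, 80 °C) would then give 31.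

3. Step 12. Cross-metathesis of the hindered 2-substituted acrylate may be sluggish, 21 may homodimerise, and E selectivity may be incomplete. Fallback, setting out from 14 and 21 and coming back at 22 (bypassing steps 9, 10 and 12): ozonolysis of 21 (O3; PPh3) would give 4-bromopentanal F11. Wittig reaction with Ph3P=C(I)CO2Me (from Ph3P=CHCO2Me and N-iodosuccinimide) would give methyl (2Z)-6-bromo-2-iodohept-2-enoate F12. Nozaki–Hiyama–Kishi coupling of F12 with 14 (CrCl2, cat. NiCl2, DMSO) would give 22 with the geometry carried over from the iodide; the C9 configuration would then rest on a chiral sulfonamide ligand instead of chelation.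

**Further compounds**

F1 | step 19 | isopropenyl enoate alcohol (22 with a C(CH3)=CH2 terminus at C4) | CC(C)(C)[Si](C)(C)OCC1C(=O)O[C@@H]2[C@H]1[C@@H]([C@@H](O)/C(C(=O)OC)=C\CCC(C)=C)OC2O[Si](CC)(CC)CC
F2 | step 19 | C9 TBS ether of F1 | CC(C)(C)[Si](C)(C)OCC1C(=O)O[C@@H]2[C@H]1[C@@H]([C@@H](O[Si](C)(C)C(C)(C)C)/C(C(=O)OC)=C\CCC(C)=C)OC2O[Si](CC)(CC)CC
F3 | step 19 | C5,C8-diol with isopropenyl terminus | CC(C)(C)[Si](C)(C)OCC1C(=O)O[C@@H](CO)[C@H]1[C@H](O)[C@@H](O[Si](C)(C)C(C)(C)C)/C(C(=O)OC)=C\CCC(C)=C
F4 | step 19 | C5 triethylsilyl ether of F3 | CC(C)(C)[Si](C)(C)OCC1C(=O)O[C@@H](CO[Si](CC)(CC)CC)[C@H]1[C@H](O)[C@@H](O[Si](C)(C)C(C)(C)C)/C(C(=O)OC)=C\CCC(C)=C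
F5 | step 19 | C8 angelate of F4 | CC(C)(C)[Si](C)(C)OCC1C(=O)O[C@@H](CO[Si](CC)(CC)CC)[C@H]1[C@H](OC(=O)/C(C)=C\C)[C@@H](O[Si](C)(C)C(C)(C)C)/C(C(=O)OC)=C\CCC(C)=C
F6 | step 19 | C5 aldehyde with isopropenyl terminus | CC(C)(C)[Si](C)(C)OCC1C(=O)O[C@@H](C=O)[C@H]1[C@H](OC(=O)/C(C)=C\C)[C@@H](O[Si](C)(C)C(C)(C)C)/C(C(=O)OC)=C\CCC(C)=C
F7 | step 19 | C5 vinyl compound (ring-closing metathesis substrate) | CC(C)(C)[Si](C)(C)OCC1C(=O)O[C@@H](C=C)[C@H]1[C@H](OC(=O)/C(C)=C\C)[C@@H](O[Si](C)(C)C(C)(C)C)/C(C(=O)OC)=C\CCC(C)=C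
F8 | step 19 | (4Z)-cyclodecadiene (C4=C5 alkene, C3 and C6 cis) | CC(C)(C)[Si](C)(C)OCC1C(=O)O[C@@H]2[C@H]1[C@H](OC(=O)/C(C)=C\C)[C@@H](O[Si](C)(C)C(C)(C)C)/C(C(=O)OC)=C\CC/C(C)=C\2
F9 | step 18 | C4 phenyl sulfide of 29 | CC(C)(C)[Si](C)(C)OCC1C(=O)O[C@@H](CO[Si](CC)(CC)CC)[C@H]1[C@H](OC(=O)/C(C)=C\C)[C@@H](O[Si](C)(C)C(C)(C)C)/C(C(=O)OC)=C\CCC(C)Sc1ccccc1
F10 | step 18 | C4 phenyl sulfide C5 aldehyde | CC(C)(C)[Si](C)(C)OCC1C(=O)O[C@@H](C=O)[C@H]1[C@H](OC(=O)/C(C)=C\C)[C@@H](O[Si](C)(C)C(C)(C)C)/C(C(=O)OC)=C\CCC(C)Sc1ccccc1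
F11 | step 12 | 4-bromopentanal | CC(Br)CCC=O
F12 | step 12 | methyl (2Z)-6-bromo-2-iodohept-2-enoate | COC(=O)/C(I)=C/CCC(C)Br
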